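The runs are calculated for an exercise; noise was put on by code.

X appears in the south-east run at a steady 2.14 mM min⁻¹ over the first 8.00 min, whereas the north run, where G is the limiting reagent, makes X ever more slowly as c_G falls.

| flask | D | G | Z | remark |
|---|---|---|---|---|
| south | 36 mM | 55 mM | 0.36 mM | run made earlier |
| south-east | 36 mM | 87 mM | 0.36 mM | run made earlier |
| north | 54 mM | 39.6 mM | 0.36 mM | run made earlier |
| flask | 36 mM | 39.6 mM | 0.36 mM |  |

| run | time / min | X / % |
|---|---|---|
| south | 2.50 | 14.0 |
| south | 8.00 | 46.2 |
| south | 15.0 | 79.4 |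
| south | 20.0 | 96.5 |
| south | 30.0 | 98.0 |
| south | 40.0 | 99.7 |
| south-east | 3.00 | 19.0 |
| south-east | 5.00 | 29.8 |
| south-east | 8.00 | 47.5 |
| south-east | 15.0 | 83.8 |
| south-east | 25.0 | 100.6 |
| south-east | 40.0 | 99.5 |
| north | 4.00 | 15.9 |
| north | 10.0 | 36.5 |
| north | 20.0 | 57.9 |
| north | 30.0 | 67.4 |
| north | 40.0 | 72.7 |

(standard deviation of a reading: 1 percentage point)

* apparent order in Z when 30% of the D are converted (percent change of the rate of making X for one percent more Z charged)
* apparent order in G when 30% of the D are converted (percent change of the rate of making X for one percent more G charged)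

Between 10.0 min and 20.0 min the north run makes X at 1.16 mM min⁻¹ while c_G stands near 14.1 mM, if one G goes with each X, so we read a rate per unit of c_G of 0.0819 min⁻¹. We carry the crossing concentration, the c_G at which this G-proportional rate would equal the plateau rate, 26.1 mM. In the flask at 30% conversion c_G is 28.8 mM, just above the crossing, and adding the two as resistances in series gives our own order in G of 0.475.

The forecast's order in G, 0.37 (0.22 to 0.55), is lower than ours, and it puts the order in Z at 1 (0.6 to 1.3), with the words “Z was never varied, so I assume about first order”.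

The flask gives 0.30 in G and 0.80 in Z, both lower than the forecast and inside its ranges.

    G + Z → Q (k = 1230 M⁻¹ min⁻¹)
    D + Q → L (k = 7670 M⁻¹ min⁻¹)
    L ⇌ Z + X (K = 0.0340 M, k = 10.1 min⁻¹)
    2 L ⇌ J, settled at all times (K = 1100 M⁻¹)
    2 Z → E (k = 310 M⁻¹ min⁻¹)

At 30% conversion in the flask, with L, the resting state, at 55.8% of the catalyst and Z at 14.6%, G takes up Z at 1.86 mM min⁻¹, slightly below the 2.03 mM min⁻¹ at which L opens, forward step alone. By 25.0 min the flask has c_G at 5.23 mM, below the crossing of 26.1 mM, and L has fallen to 36.6% while Z stands at 22.3%.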